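**Strategy.** Ring B of the octahydronaphthalene (C1 bearing Me and NHCHO, C2, C3, C4 bearing the oxane, C4a, C8a) is cut into a four-carbon diene C3=C4–C4a=C8a and a two-carbon unit C2=C1. The key step is the Diels–Alder union of a 2-(oxanyl) semicyclic diene, made from (S)-linalool and an enantiopure silyloxycyclohexenyl unit, with 2-nitropropene. It forms the C2–C3 and C1–C8a bonds, ring B and the C8a and quaternary C1 stereocentres, steered by a traceless allylic silyloxy group. The resulting C4=C4a alkene and the ring-A oxygen are then used to set C4a, C4 and the C5=C6 alkene.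

Key step: step 7

Remark: (S)-linalool, 2-bromocyclohex-2-en-1-one and freshly distilled 2-nitropropene are taken as purchasable; "Ox" denotes the (2S,5S)-5-chloro-2,6,6-trimethyloxan-2-yl group; 17 is carried as a mixture of C2 epimers because that centre becomes sp2 in step 12.

Step 1
Reactants: 1 (S)-linalool
Product: 2 (3S,6S)-3-chloro-6-ethenyl-2,2,6-trimethyloxane
Conditions: N-chlorosuccinimide, Ph3P=S (10 mol %), CH2Cl2, −20 °C
Reagents that add atoms: N-chlorosuccinimide, O=C1CCC(=O)N1Cl
Why: Chloronium-induced 6-endo (Markovnikov) chloroetherification, in which the tertiary hydroxyl opens the chloronium ion of the trisubstituted alkene at its tertiary carbon with anti addition; a chair transition state with equatorial chlorine and the slimmer vinyl group axial should favour the required (3S,6S) isomer, the 3-epimer and any oxolane by-product being removed by chromatography, while the quaternary centre comes unchanged from linalool.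

Step 2
Reactants: 2 (3S,6S)-3-chloro-6-ethenyl-2,2,6-trimethyloxane
Product: 3 1-Ox-ethan-1-one (methyl ketone)
Conditions: PdCl2 (10 mol %), CuCl, O2 (1 atm), DMF/H2O, rt
Reagents that add atoms: water, O
Why: Tsuji–Wacker oxidation, in which Markovnikov hydroxypalladation of the monosubstituted vinyl group should give the methyl ketone without touching a stereocentre.

Step 3
Reactants: 3 1-Ox-ethan-1-one
Product: 4 1-Ox-ethenyl trifluoromethanesulfonate
Conditions: KN(SiMe3)2, THF, −78 °C; PhNTf2
Reagents that add atoms: N-phenylbis(trifluoromethanesulfonimide), O=S(=O)(C(F)(F)F)N(c1ccccc1)S(=O)(=O)C(F)(F)F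
Why: Enol triflate formation through the potassium enolate of the only enolisable side (the methyl group), no stereocentre being affected.

Step 4
Reactants: 5 2-bromocyclohex-2-en-1-one
Product: 6 (1S)-2-bromocyclohex-2-en-1-ol
Conditions: (R)-2-methyl-CBS-oxazaborolidine (10 mol %), BH3·SMe2, THF, −20 °C
Reagents that add atoms: none
Why: Corey–Bakshi–Shibata reduction, in which the bromovinyl carbon acts as the large group so that the (R)-catalyst should deliver hydride to give the (S)-allylic alcohol, the centre that later steers the cycloaddition.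

Step 5
Reactants: 6 (1S)-2-bromocyclohex-2-en-1-ol
Product: 7 {[(1S)-2-bromocyclohex-2-en-1-yl]oxy}(tert-butyl)dimethylsilane
Conditions: TBSCl, imidazole, DMF, rt
Reagents that add atoms: tert-butyldimethylsilyl chloride, CC(C)(C)[Si](C)(C)Cl
Why: Standard silylation of a secondary alcohol, giving the bulky silyl ether that serves as the facial control element of step 7.

Step 6
Reactants: 7 {[(1S)-2-bromocyclohex-2-en-1-yl]oxy}(tert-butyl)dimethylsilane; 4 1-Ox-ethenyl trifluoromethanesulfonate
Product: 10 tert-butyl{[(1S)-2-(1-Ox-ethenyl)cyclohex-2-en-1-yl]oxy}dimethylsilane (diene), via alkenyllithium 8 (not isolated), via alkenylzinc chloride 9 (not isolated)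
Conditions: t-BuLi (2 equiv), THF, −78 °C; ZnCl2; then 4, Pd(PPh3)4 (5 mol %), THF, 50 °C
Reagents that add atoms: none
Why: Negishi coupling, in which lithium–bromine exchange and transmetallation to zinc give an alkenylzinc that couples with the alkenyl triflate under zerovalent palladium catalysis with retention of both alkene positions, no stereocentre being touched.

Step 7
Reactants: 10 tert-butyl{[(1S)-2-(1-Ox-ethenyl)cyclohex-2-en-1-yl]oxy}dimethylsilane; 11 2-nitropropene
Product: 12 tert-butyl{[(1S,4aS,5R)-5-methyl-5-nitro-8-Ox-1,2,3,4,4a,5,6,7-octahydronaphthalen-1-yl]oxy}dimethylsilane (C8=C8a alkene; OTBS and H-4a on one face, nitro on the other)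
Conditions: 11 (3 equiv), BHT (cat.), toluene, 50 °C
Reagents that add atoms: none
Why: Thermal normal-demand Diels–Alder reaction (intermolecular, concerted but asynchronous [4+2] cycloaddition), in which the unsubstituted diene terminus, the more nucleophilic end of a diene carrying an alkyl group at its inner carbon and a ring substituent at its other terminus, bonds to the CH2 of the nitroalkene and the ring terminus bonds to the nitro-bearing carbon, the regiochemistry known for 1-vinylcyclohexenes with nitroalkenes. Ring B is closed as a cyclohexene in this single bimolecular [4+2] event, both new bonds lying in ring B and no other ring being formed. The ring-fusion CH is set by the π-face: allylic strain with the oxanyl-bearing diene carbon should hold the OTBS group pseudoaxial, so the dienophile adds anti to it. The quaternary C(Me)(NO2) centre is set relative to it by the Alder endo rule (nitro endo, methyl exo), which places nitro cis to the ring-A CH2 and methyl cis to the new ring-fusion hydrogen. The step needs regio-, endo/exo- and facial selectivity, secured respectively by the diene substitution pattern, the nitro group and the silyloxy stereocentre; the hindered cisoid diene conformation is the main risk.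

Step 8
Reactants: 12 silyl ether cycloadduct
Product: 13 (1S,4aS,5R)-5-methyl-5-nitro-8-Ox-1,2,3,4,4a,5,6,7-octahydronaphthalen-1-ol
Conditions: Bu4NF, THF, 0 °C to rt
Reagents that add atoms: none
Why: Fluoride-mediated cleavage of the silyl ether driven by Si–F bond formation, with no change at any stereocentre.

Step 9
Reactants: 13 allylic alcohol
Product: 15 (4aS,5R,8aR)-5-methyl-5-nitro-8-Ox-3,4,4a,5,6,8a-hexahydronaphthalen-1(2H)-one (β,γ-unsaturated ketone, C7=C8 alkene, cis ring fusion), via conjugated enone 14 (not isolated)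
Conditions: DMP, NaHCO3, CH2Cl2, rt; then DBU (0.1 equiv), CH2Cl2, 0 °C
Reagents that add atoms: none
Why: Dess–Martin oxidation followed by base-catalysed deconjugation through the extended dienolate, in which allylic strain between the oxanyl group and the carbonyl-bearing carbon across the tetrasubstituted alkene should make the β,γ-isomer the more stable one; the new ring-fusion hydrogen is set cis to the other one under thermodynamic control, because only the cis-fused isomer can turn the ring-A carbon out of the plane of the oxanyl-substituted alkene, and the former carbinol centre is destroyed.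

Step 10
Reactants: 15 β,γ-unsaturated ketone
Product: 16 (4aS,5R,8R,8aR)-5-methyl-5-nitro-8-Ox-octahydronaphthalen-1(2H)-one
Conditions: H2 (1 atm), [Ir(cod)(PCy3)(py)]PF6 (10 mol %), CH2Cl2, 0 °C to rt
Reagents that add atoms: none
Why: Carbonyl-directed homogeneous hydrogenation, in which the ketone oxygen, lying under ring B beside the alkene, should bind the cationic iridium and deliver H2 to the concave face, so that the new C–H is trans to the neighbouring ring-fusion hydrogen and the oxanyl group ends up equatorial.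

Step 11
Reactants: 16 saturated nitro ketone
Product: 17 (4aS,5R,8R,8aR)-2,5-dimethyl-5-nitro-8-Ox-octahydronaphthalen-1(2H)-one (C2 epimers)
Conditions: lithium diisopropylamide, THF, −78 °C; MeI
Reagents that add atoms: iodomethane, CI
Why: Kinetic enolate alkylation, in which the base removes an axial hydrogen of the unhindered α-CH2 (the ring-fusion α-hydrogen is equatorial to the ketone ring and shielded) and iodomethane gives the 2-methyl ketone as an inconsequential epimer mixture.

Step 12
Reactants: 17 2-methyl ketone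
Product: 18 (4aS,5R,8R,8aR)-2,5-dimethyl-5-nitro-8-Ox-3,4,4a,5,6,7,8,8a-octahydronaphthalen-1-yl trifluoromethanesulfonate
Conditions: KN(SiMe3)2, THF, −78 to −20 °C; PhNTf2
Reagents that add atoms: N-phenylbis(trifluoromethanesulfonimide), O=S(=O)(C(F)(F)F)N(c1ccccc1)S(=O)(=O)C(F)(F)F
Why: Regioselective enol triflate formation, in which deprotonation again at the accessible, stereoelectronically aligned methyl-bearing α-carbon gives the tetrasubstituted enolate that is trapped on oxygen, erasing the methyl-bearing stereocentre.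

Step 13
Reactants: 18 enol triflate
Product: 19 (1R,4R,4aR,8aS)-1,6-dimethyl-1-nitro-4-Ox-1,2,3,4,4a,7,8,8a-octahydronaphthalene
Conditions: Pd(OAc)2 (5 mol %), PPh3, HCO2H, n-Bu3N, DMF, 60 °C
Reagents that add atoms: none
Why: Palladium-catalysed formate reduction (hydrogenolysis) of the enol triflate, which should give the trisubstituted C5=C6 alkene at a fixed position without involving a stereocentre.

Step 14
Reactants: 19 nitro alkene
Product: 21 N-[(1R,4R,4aR,8aS)-1,6-dimethyl-4-Ox-1,2,3,4,4a,7,8,8a-octahydronaphthalen-1-yl]formamide (target), via primary amine 20 (not isolated)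
Conditions: Zn, AcOH, THF, 50 °C; then acetic formic anhydride, CH2Cl2, 0 °C
Reagents that add atoms: acetic formic anhydride, CC(=O)OC=O
Why: Zinc–acetic acid reduction of the tertiary nitro group (C–N bond untouched, configuration retained) followed by N-formylation of the hindered amine with a mixed anhydride.

**Compound list**

1 | (S)-linalool, (3S)-3,7-dimethylocta-1,6-dien-3-ol | C=C[C@](O)(C)CCC=C(C)C | starting material
2 | (3S,6S)-3-chloro-6-ethenyl-2,2,6-trimethyloxane | C=C[C@]1(C)CC[C@H](Cl)C(C)(C)O1 | intermediate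
3 | 1-[(2S,5S)-5-chloro-2,6,6-trimethyloxan-2-yl]ethan-1-one | CC(=O)[C@]1(C)CC[C@H](Cl)C(C)(C)O1 | intermediate
4 | 1-[(2S,5S)-5-chloro-2,6,6-trimethyloxan-2-yl]ethenyl trifluoromethanesulfonate | C=C(OS(=O)(=O)C(F)(F)F)[C@]1(C)CC[C@H](Cl)C(C)(C)O1 | intermediate
5 | 2-bromocyclohex-2-en-1-one | O=C1CCCC=C1Br | starting material
6 | (1S)-2-bromocyclohex-2-en-1-ol | O[C@H]1CCCC=C1Br | intermediate
7 | {[(1S)-2-bromocyclohex-2-en-1-yl]oxy}(tert-butyl)dimethylsilane | CC(C)(C)[Si](C)(C)O[C@H]1CCCC=C1Br | intermediate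
8 | [(6S)-6-(tert-butyldimethylsilyloxy)cyclohex-1-en-1-yl]lithium | CC(C)(C)[Si](C)(C)O[C@H]1CCCC=C1[Li] | intermediate
9 | [(6S)-6-(tert-butyldimethylsilyloxy)cyclohex-1-en-1-yl]zinc chloride | CC(C)(C)[Si](C)(C)O[C@H]1CCCC=C1[Zn]Cl | intermediate
10 | tert-butyl({(1S)-2-{1-[(2S,5S)-5-chloro-2,6,6-trimethyloxan-2-yl]ethenyl}cyclohex-2-en-1-yl}oxy)dimethylsilane | CC(C)(C)[Si](C)(C)O[C@H]1CCCC=C1C(=C)[C@]2(C)CC[C@H](Cl)C(C)(C)O2 | intermediate
11 | 2-nitropropene | CC(=C)[N+](=O)[O-] | starting material
12 | tert-butyl({(1S,4aS,5R)-8-[(2S,5S)-5-chloro-2,6,6-trimethyloxan-2-yl]-5-methyl-5-nitro-1,2,3,4,4a,5,6,7-octahydronaphthalen-1-yl}oxy)dimethylsilane | CC(C)(C)[Si](C)(C)O[C@H]1CCC[C@H]2C1=C([C@]3(C)CC[C@H](Cl)C(C)(C)O3)CC[C@@]2(C)[N+](=O)[O-] | intermediate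
13 | (1S,4aS,5R)-8-[(2S,5S)-5-chloro-2,6,6-trimethyloxan-2-yl]-5-methyl-5-nitro-1,2,3,4,4a,5,6,7-octahydronaphthalen-1-ol | O[C@H]1CCC[C@H]2C1=C([C@]3(C)CC[C@H](Cl)C(C)(C)O3)CC[C@@]2(C)[N+](=O)[O-] | intermediate
14 | (4aS,5R)-8-[(2S,5S)-5-chloro-2,6,6-trimethyloxan-2-yl]-5-methyl-5-nitro-3,4,4a,5,6,7-hexahydronaphthalen-1(2H)-one | O=C1CCC[C@H]2C1=C([C@]3(C)CC[C@H](Cl)C(C)(C)O3)CC[C@@]2(C)[N+](=O)[O-] | intermediate
15 | (4aS,5R,8aR)-8-[(2S,5S)-5-chloro-2,6,6-trimethyloxan-2-yl]-5-methyl-5-nitro-3,4,4a,5,6,8a-hexahydronaphthalen-1(2H)-one | O=C1CCC[C@H]2[C@@H]1C(=CC[C@@]2(C)[N+](=O)[O-])[C@]3(C)CC[C@H](Cl)C(C)(C)O3 | intermediate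
16 | (4aS,5R,8R,8aR)-8-[(2S,5S)-5-chloro-2,6,6-trimethyloxan-2-yl]-5-methyl-5-nitro-octahydronaphthalen-1(2H)-one | O=C1CCC[C@H]2[C@@H]1[C@@H](CC[C@@]2(C)[N+](=O)[O-])[C@]3(C)CC[C@H](Cl)C(C)(C)O3 | intermediate
17 | (4aS,5R,8R,8aR)-8-[(2S,5S)-5-chloro-2,6,6-trimethyloxan-2-yl]-2,5-dimethyl-5-nitro-octahydronaphthalen-1(2H)-one, C2 epimers | O=C1C(C)CC[C@H]2[C@@H]1[C@@H](CC[C@@]2(C)[N+](=O)[O-])[C@]3(C)CC[C@H](Cl)C(C)(C)O3 | intermediate
18 | (4aS,5R,8R,8aR)-8-[(2S,5S)-5-chloro-2,6,6-trimethyloxan-2-yl]-2,5-dimethyl-5-nitro-3,4,4a,5,6,7,8,8a-octahydronaphthalen-1-yl trifluoromethanesulfonate | CC1=C(OS(=O)(=O)C(F)(F)F)[C@H]2[C@H]([C@]3(C)CC[C@H](Cl)C(C)(C)O3)CC[C@@](C)([N+](=O)[O-])[C@H]2CC1 | intermediate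
19 | (1R,4R,4aR,8aS)-4-[(2S,5S)-5-chloro-2,6,6-trimethyloxan-2-yl]-1,6-dimethyl-1-nitro-1,2,3,4,4a,7,8,8a-octahydronaphthalene | CC1=C[C@H]2[C@H]([C@]3(C)CC[C@H](Cl)C(C)(C)O3)CC[C@@](C)([N+](=O)[O-])[C@H]2CC1 | intermediate
20 | (1R,4R,4aR,8aS)-4-[(2S,5S)-5-chloro-2,6,6-trimethyloxan-2-yl]-1,6-dimethyl-1,2,3,4,4a,7,8,8a-octahydronaphthalen-1-amine | CC1=C[C@H]2[C@H]([C@]3(C)CC[C@H](Cl)C(C)(C)O3)CC[C@@](C)(N)[C@H]2CC1 | intermediate
21 | N-[(1R,4R,4aR,8aS)-4-[(2S,5S)-5-chloro-2,6,6-trimethyloxan-2-yl]-1,6-dimethyl-1,2,3,4,4a,7,8,8a-octahydronaphthalen-1-yl]formamide | CC1=C[C@H]2[C@H]([C@]3(C)CC[C@H](Cl)C(C)(C)O3)CC[C@@](C)(NC=O)[C@H]2CC1 | target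

**Totals.** Total step count: 14. Longest linear sequence: 12 steps (steps 1–3 and 6–14, from 1).

**Steps most likely to fail**

Step 7. The twisted, hindered cisoid geometry of diene 10 (oxanyl group against the silyloxy-bearing ring carbon) may make the cycloaddition slower than polymerisation of the nitroalkene, or erode endo and facial selectivity. The fallback sets out from 10: fluoride desilylation gives the dienol (1S)-2-(1-Ox-ethenyl)cyclohex-2-en-1-ol F1, and Dess–Martin oxidation gives the cross-conjugated dienone 2-(1-Ox-ethenyl)cyclohex-2-en-1-one F2, in which the flat carbonyl replaces the pseudoaxial group. Its polar, strongly asynchronous Diels–Alder reaction with 11 should form the same two bonds and deliver enone 14 directly. Facial control is given up in exchange for reactivity, so the adduct from the wrong π-face is removed by chromatography. The route is rejoined at 14.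

Step 10. Hydrogen may be delivered from the exposed convex face, or an iridium hydride may move the alkene back into conjugation. The fallback sets out from 15: LiBH(s-Bu)3 reduction (hydride from the open equatorial direction) should give the axial alcohol (1R,4aS,5R,8aR)-5-methyl-5-nitro-8-Ox-1,2,3,4,4a,5,6,8a-octahydronaphthalen-1-ol F3, whose hydroxyl sits directly under the alkene. Hydroxyl-directed hydrogenation with the same cationic iridium complex then gives the saturated alcohol (1R,4aS,5R,8R,8aR)-5-methyl-5-nitro-8-Ox-decahydronaphthalen-1-ol F4, and Dess–Martin oxidation returns to 16.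

Step 1. Ring closure may go 5-exo to the oxolane, and selection between the two chloride epimers may be poor. The fallback sets out from 1: Shi epoxidation (ketone enantiomer chosen for the 6R epoxide) gives the epoxy alcohol (3S)-5-[(2R)-3,3-dimethyloxiran-2-yl]-3-methylpent-1-en-3-ol F5. Acid-catalysed (camphorsulfonic acid) 6-endo opening at the tertiary epoxide carbon gives the pyranol (3R,6S)-6-ethenyl-2,2,6-trimethyloxan-3-ol F6, the oxolane isomer being separated. Sulfonylation with ClCH2SO2Cl and pyridine gives the chloromethanesulfonate (3R,6S)-6-ethenyl-2,2,6-trimethyloxan-3-yl chloromethanesulfonate F7, and SN2 displacement with LiCl in DMF (inversion) returns to 2.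

**Further compounds**

F1 | step 7 | (1S)-2-{1-[(2S,5S)-5-chloro-2,6,6-trimethyloxan-2-yl]ethenyl}cyclohex-2-en-1-ol | O[C@H]1CCCC=C1C(=C)[C@]2(C)CC[C@H](Cl)C(C)(C)O2
F2 | step 7 | 2-{1-[(2S,5S)-5-chloro-2,6,6-trimethyloxan-2-yl]ethenyl}cyclohex-2-en-1-one | O=C1CCCC=C1C(=C)[C@]2(C)CC[C@H](Cl)C(C)(C)O2
F3 | step 10 | (1R,4aS,5R,8aR)-8-[(2S,5S)-5-chloro-2,6,6-trimethyloxan-2-yl]-5-methyl-5-nitro-1,2,3,4,4a,5,6,8a-octahydronaphthalen-1-ol | O[C@@H]1CCC[C@H]2[C@@H]1C(=CC[C@@]2(C)[N+](=O)[O-])[C@]3(C)CC[C@H](Cl)C(C)(C)O3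
F4 | step 10 | (1R,4aS,5R,8R,8aR)-8-[(2S,5S)-5-chloro-2,6,6-trimethyloxan-2-yl]-5-methyl-5-nitro-decahydronaphthalen-1-ol | O[C@@H]1CCC[C@H]2[C@@H]1[C@@H](CC[C@@]2(C)[N+](=O)[O-])[C@]3(C)CC[C@H](Cl)C(C)(C)O3
F5 | step 1 | (3S)-5-[(2R)-3,3-dimethyloxiran-2-yl]-3-methylpent-1-en-3-ol | C=C[C@](O)(C)CC[C@@H]1C(C)(C)O1
F6 | step 1 | (3R,6S)-6-ethenyl-2,2,6-trimethyloxan-3-ol | C=C[C@]1(C)CC[C@@H](O)C(C)(C)O1
F7 | step 1 | (3R,6S)-6-ethenyl-2,2,6-trimethyloxan-3-yl chloromethanesulfonate | C=C[C@]1(C)CC[C@@H](OS(=O)(=O)CCl)C(C)(C)O1
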